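A direct plan would cut the bond between the diaryl ether oxygen and ring A: CuI-catalysed Ullmann coupling of aryl bromide A1 (methyl 2-bromo-4-methyl-6-(prenyloxy)benzoate) with the ring B phenol A2 (2-(silyloxymethyl)-4-methoxy-6-(prenyloxy)phenol), then desilylation. Its weakest steps would be:
- the Ullmann coupling itself, which would have to join a phenol flanked by two ortho substituents to a bromide ortho to an ester, so that the heat required would approach the Claisen rearrangement range of two aryl prenyl ethers;
- the exchange of one hydroxyl of orcinol A3 for bromine by amination, diazotisation and Sandmeyer reaction, which would spend several harsh steps without forming any skeletal bond;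
- the ortho-lithiation of the bromoarene between Br and OR for carboxylation, where benzyne formation and halogen migration would compete.

Ring A is built, not coupled. Its C1(CO2Me)–C2(O-prenyl)–C3H–C4(CH3) unit is C3–C6 of a 3-carbomethoxy-2-pyrone, and its C5H–C6(OAr) unit is the triple bond of an aryl ethynyl ether made from the ring B phenol and trichloroethylene. One inverse-electron-demand Diels–Alder/retro-Diels–Alder operation forms the C1–C6 and C4–C5 bonds, expels CO2 and delivers the fully substituted benzoate with the ester between its two oxygens. The diaryl ether carbon–oxygen bond is thus made by adding a phenoxide to dichloroacetylene: no hindered aryl halide, no Sandmeyer sequence, no ortho-lithiation and no copper coupling are needed.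

Key step: step 9

Remark: the target is achiral, so no stereocentre has to be set. Ring A is numbered from the ester-bearing carbon C1 (C2 prenyloxy, C4 methyl, C6 aryloxy) and ring B from the ether-bearing carbon C1 (C2 hydroxymethyl, C4 methoxy, C6 prenyloxy). "Prenyl" means 3-methylbut-2-en-1-yl.

Step 1
Reactants: 1 dimethyl malonate; 2 diketene (4-methylideneoxetan-2-one)
Product: 4 methyl 4-hydroxy-6-methyl-2-oxo-2H-pyran-3-carboxylate, via acetoacetylmalonate 3 (not isolated)
Conditions: NaH (2.0 equiv), THF, 0 °C; diketene (1.1 equiv), 0 °C to reflux; then aq. HCl, 0 °C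
Reagents that add atoms: none
Why: C-acylation of sodium dimethyl malonate by ring opening of diketene gives the acetoacetylmalonate, whose ketone enolate oxygen lactonises onto one ester (acyl substitution, loss of methoxide) to the 3-carbomethoxy-4-hydroxy-2-pyrone, the established diketene route to 3-acyl-4-hydroxy-2-pyrones.

Step 2
Reactants: 4 methyl 4-hydroxy-6-methyl-2-oxo-2H-pyran-3-carboxylate
Product: 5 methyl 6-methyl-4-[(3-methylbut-2-en-1-yl)oxy]-2-oxo-2H-pyran-3-carboxylate
Conditions: 3-methylbut-2-en-1-ol (1.2 equiv), PPh3 (1.3 equiv), DIAD (1.3 equiv), THF, 0 °C to rt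
Reagents that add atoms: 3-methylbut-2-en-1-ol (prenyl alcohol), CC(C)=CCO
Why: Mitsunobu etherification, in which the strongly acidic 4-hydroxyl (a vinylogous carboxylic acid) is alkylated by the alkoxyphosphonium ion of prenyl alcohol by SN2 at the primary carbon, the conditions known to favour 4-O-alkylation of 4-hydroxy-2-pyrones over C-alkylation.

Step 3
Reactants: 6 2-bromo-5-methoxyphenol
Product: 7 1-bromo-4-methoxy-2-[(3-methylbut-2-en-1-yl)oxy]benzene
Conditions: prenyl bromide (1.2 equiv), K2CO3, DMF, rt
Reagents that add atoms: 1-bromo-3-methylbut-2-ene (prenyl bromide), CC(C)=CCBr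
Why: Williamson etherification, the phenoxide attacking the primary allylic bromide by SN2 under mild conditions that give O-prenylation only.

Step 4
Reactants: 7 1-bromo-4-methoxy-2-[(3-methylbut-2-en-1-yl)oxy]benzene
Product: 10 4-methoxy-2-[(3-methylbut-2-en-1-yl)oxy]phenol, via aryllithium 8 (not isolated), via lithium aryltrimethoxyborate 9 (not isolated)
Conditions: n-BuLi (1.1 equiv), THF, −78 °C; B(OMe)3 (1.5 equiv), −78 °C to rt; then 30% H2O2, aq. NaOH, 0 °C to rt; aq. HCl to pH 5
Reagents that add atoms: hydrogen peroxide, OO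
Why: Bromine–lithium exchange, borylation and alkaline peroxide oxidation (1,2-aryl shift from boron to oxygen) replace Br by OH at the same carbon with no regiochemical ambiguity, and alkaline H2O2 does not epoxidise the isolated trisubstituted alkene.

Step 5
Reactants: 10 4-methoxy-2-[(3-methylbut-2-en-1-yl)oxy]phenol
Product: 11 2-(hydroxymethyl)-4-methoxy-6-[(3-methylbut-2-en-1-yl)oxy]phenol
Conditions: 37% aq. CH2O (3 equiv), NaOH (1.1 equiv), H2O/THF, rt; then AcOH to pH 6
Reagents that add atoms: formaldehyde, C=O
Why: Lederer–Manasse hydroxymethylation, in which the phenoxide attacks formaldehyde through its only free ortho carbon (the para position carries OMe), while room temperature and excess formaldehyde hold back condensation to diarylmethanes.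

Step 6
Reactants: 11 2-(hydroxymethyl)-4-methoxy-6-[(3-methylbut-2-en-1-yl)oxy]phenol
Product: 12 2-{[(tert-butyldimethylsilyl)oxy]methyl}-4-methoxy-6-[(3-methylbut-2-en-1-yl)oxy]phenol
Conditions: TBSCl (1.05 equiv), imidazole, CH2Cl2, 0 °C
Reagents that add atoms: tert-butyldimethylsilyl chloride, CC(C)(C)[Si](C)(C)Cl
Why: Silyl ether formation, the unhindered primary benzylic alcohol being silylated much faster than the hydrogen-bonded phenol between two ortho substituents, which must stay free.

Step 7
Reactants: 12 2-{[(tert-butyldimethylsilyl)oxy]methyl}-4-methoxy-6-[(3-methylbut-2-en-1-yl)oxy]phenol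
Product: 13 tert-butyl[(2-{[(E)-1,2-dichloroethenyl]oxy}-5-methoxy-3-[(3-methylbut-2-en-1-yl)oxy]phenyl)methoxy]dimethylsilane
Conditions: trichloroethylene (2 equiv), K2CO3 (2 equiv), DMF, 70 °C
Reagents that add atoms: trichloroethylene, ClC=C(Cl)Cl
Why: Base-mediated dehydrochlorination of trichloroethylene gives dichloroacetylene in the flask, to which the phenoxide adds in anti fashion (nucleophilic addition to a haloalkyne, then protonation) to give the (E)-1,2-dichlorovinyl ether, so the future diaryl ether C–O bond is formed without any aryl halide.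

Step 8
Reactants: 13 tert-butyl[(2-{[(E)-1,2-dichloroethenyl]oxy}-5-methoxy-3-[(3-methylbut-2-en-1-yl)oxy]phenyl)methoxy]dimethylsilane
Product: 16 tert-butyl{[2-(ethynyloxy)-5-methoxy-3-[(3-methylbut-2-en-1-yl)oxy]phenyl]methoxy}dimethylsilane, via chloroethynyl ether 14 (not isolated), via lithium acetylide 15 (not isolated)
Conditions: n-BuLi (2.3 equiv), THF, −78 to −40 °C; then sat. aq. NH4Cl, −78 °C; used at once
Reagents that add atoms: none
Why: Dehydrochlorination by n-BuLi to the chloroalkynyl ether followed by chlorine–lithium exchange and low-temperature protonation is the established route from 1,2-dichlorovinyl ethers to terminal ynol ethers, and silyl and prenyl ethers tolerate n-BuLi at −78 °C.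

Step 9
Reactants: 5 methyl 6-methyl-4-[(3-methylbut-2-en-1-yl)oxy]-2-oxo-2H-pyran-3-carboxylate; 16 tert-butyl{[2-(ethynyloxy)-5-methoxy-3-[(3-methylbut-2-en-1-yl)oxy]phenyl]methoxy}dimethylsilane
Product: 18 methyl 2-[2-{[(tert-butyldimethylsilyl)oxy]methyl}-4-methoxy-6-[(3-methylbut-2-en-1-yl)oxy]phenoxy]-4-methyl-6-[(3-methylbut-2-en-1-yl)oxy]benzoate, via bicyclic lactone 17 (not isolated)
Conditions: 5 (1.5 equiv), PhMe (1 M), 110 °C, sealed tube, Ar, 24–48 h
Reagents that add atoms: none
Why: Inverse-electron-demand Diels–Alder reaction followed by retro-Diels–Alder loss of CO2: the electron-rich alkyne of 16 adds across C3 and C6 of pyrone 5, whose diene is polarised by the lactone carbonyl and the C3 ester, and the 2-oxabicyclo[2.2.2]octadienone 17 then extrudes CO2 to give the benzene ring directly, with no elimination or oxidation needed because the 2π partner is an alkyne. The closest known reaction type is the annulation of 3-carbomethoxy-2-pyrones with 1,1-dialkoxyethenes, enol ethers and ynamines, which places the heteroatom-bearing carbon next to the ester carbon; aryl alkynyl ethers are weaker nucleophiles than these partners and the 4-alkoxy group of 5 donates into the diene, so this step carries the risk of the route. Ring A is closed by a [4+2] cycloaddition that forms C1–C6 and C4–C5 and is aromatised by a retro-[4+2]; the two bridgehead stereocentres of racemic 17 are lost with CO2. The selectivity needed is regiochemical: the unsubstituted, nucleophilic β-carbon of the ynol ether must bond to pyrone C6, the terminus of the doubly activated dienoate, and the oxygen-bearing carbon to C3, which puts ArO at C6, CO2Me at C1, O-prenyl at C2 and CH3 at C4 between two CH. A temperature of 110 °C stays below the usual range of aryl prenyl ether Claisen rearrangement, and 16 has neither a β-hydrogen on its O-substituent nor an allylic or benzylic O-substituent, so the retro-ene and [3,3] decomposition paths of ynol ethers are closed.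

Step 10
Reactants: 18 methyl 2-[2-{[(tert-butyldimethylsilyl)oxy]methyl}-4-methoxy-6-[(3-methylbut-2-en-1-yl)oxy]phenoxy]-4-methyl-6-[(3-methylbut-2-en-1-yl)oxy]benzoate
Product: 19 methyl 2-[2-(hydroxymethyl)-4-methoxy-6-[(3-methylbut-2-en-1-yl)oxy]phenoxy]-4-methyl-6-[(3-methylbut-2-en-1-yl)oxy]benzoate
Conditions: Bu4NF (1.2 equiv), AcOH (1.2 equiv), THF, 0 °C to rt
Reagents that add atoms: none
Why: Fluoride-induced desilylation (Si–F bond formation) frees the primary alcohol, and the acetic acid buffer keeps the alkoxide from attacking the neighbouring hindered methyl ester.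

**Compound list**
1 | dimethyl malonate | COC(=O)CC(=O)OC | starting material
2 | diketene (4-methylideneoxetan-2-one) | C=C1CC(=O)O1 | starting material
3 | dimethyl 2-(3-oxobutanoyl)propanedioate (sodium enolate in the flask, not isolated) | CC(=O)CC(=O)C(C(=O)OC)C(=O)OC | intermediate
4 | methyl 4-hydroxy-6-methyl-2-oxo-2H-pyran-3-carboxylate | COC(=O)C1=C(O)C=C(C)OC1=O | intermediate
5 | methyl 6-methyl-4-[(3-methylbut-2-en-1-yl)oxy]-2-oxo-2H-pyran-3-carboxylate | COC(=O)C1=C(OCC=C(C)C)C=C(C)OC1=O | intermediate
6 | 2-bromo-5-methoxyphenol | COc1ccc(Br)c(O)c1 | starting material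
7 | 1-bromo-4-methoxy-2-[(3-methylbut-2-en-1-yl)oxy]benzene | COc1ccc(Br)c(OCC=C(C)C)c1 | intermediate
8 | {4-methoxy-2-[(3-methylbut-2-en-1-yl)oxy]phenyl}lithium (not isolated) | [Li]c1ccc(OC)cc1OCC=C(C)C | intermediate
9 | lithium trimethoxy{4-methoxy-2-[(3-methylbut-2-en-1-yl)oxy]phenyl}borate (not isolated) | [Li+].CO[B-](OC)(OC)c1ccc(OC)cc1OCC=C(C)C | intermediate
10 | 4-methoxy-2-[(3-methylbut-2-en-1-yl)oxy]phenol | COc1ccc(O)c(OCC=C(C)C)c1 | intermediate
11 | 2-(hydroxymethyl)-4-methoxy-6-[(3-methylbut-2-en-1-yl)oxy]phenol | COc1cc(CO)c(O)c(OCC=C(C)C)c1 | intermediate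
12 | 2-{[(tert-butyldimethylsilyl)oxy]methyl}-4-methoxy-6-[(3-methylbut-2-en-1-yl)oxy]phenol | COc1cc(CO[Si](C)(C)C(C)(C)C)c(O)c(OCC=C(C)C)c1 | intermediate
13 | tert-butyl[(2-{[(E)-1,2-dichloroethenyl]oxy}-5-methoxy-3-[(3-methylbut-2-en-1-yl)oxy]phenyl)methoxy]dimethylsilane | Cl/C=C(/Cl)Oc1c(CO[Si](C)(C)C(C)(C)C)cc(OC)cc1OCC=C(C)C | intermediate
14 | tert-butyl{[2-[(chloroethynyl)oxy]-5-methoxy-3-[(3-methylbut-2-en-1-yl)oxy]phenyl]methoxy}dimethylsilane (not isolated) | ClC#COc1c(CO[Si](C)(C)C(C)(C)C)cc(OC)cc1OCC=C(C)C | intermediate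
15 | lithium acetylide of 16, {[2-{[(tert-butyldimethylsilyl)oxy]methyl}-4-methoxy-6-[(3-methylbut-2-en-1-yl)oxy]phenoxy]ethynyl}lithium (not isolated) | [Li]C#COc1c(CO[Si](C)(C)C(C)(C)C)cc(OC)cc1OCC=C(C)C | intermediate
16 | tert-butyl{[2-(ethynyloxy)-5-methoxy-3-[(3-methylbut-2-en-1-yl)oxy]phenyl]methoxy}dimethylsilane | C#COc1c(CO[Si](C)(C)C(C)(C)C)cc(OC)cc1OCC=C(C)C | intermediate
17 | methyl 8-[2-{[(tert-butyldimethylsilyl)oxy]methyl}-4-methoxy-6-[(3-methylbut-2-en-1-yl)oxy]phenoxy]-1-methyl-5-[(3-methylbut-2-en-1-yl)oxy]-3-oxo-2-oxabicyclo[2.2.2]octa-5,7-diene-4-carboxylate (racemic, not isolated) | COC(=O)C12C(=O)OC(C)(C=C1OCC=C(C)C)C=C2Oc1c(CO[Si](C)(C)C(C)(C)C)cc(OC)cc1OCC=C(C)C | intermediate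
18 | methyl 2-[2-{[(tert-butyldimethylsilyl)oxy]methyl}-4-methoxy-6-[(3-methylbut-2-en-1-yl)oxy]phenoxy]-4-methyl-6-[(3-methylbut-2-en-1-yl)oxy]benzoate | COC(=O)c1c(OCC=C(C)C)cc(C)cc1Oc1c(CO[Si](C)(C)C(C)(C)C)cc(OC)cc1OCC=C(C)C | intermediate
19 | methyl 2-[2-(hydroxymethyl)-4-methoxy-6-[(3-methylbut-2-en-1-yl)oxy]phenoxy]-4-methyl-6-[(3-methylbut-2-en-1-yl)oxy]benzoate (CNP0561346.0, achiral) | COC(=O)c1c(OCC=C(C)C)cc(C)cc1Oc1c(CO)cc(OC)cc1OCC=C(C)C | target

Total step count: 10. Longest linear sequence: 8 (steps 3 to 10, from 2-bromo-5-methoxyphenol); the pyrone branch (steps 1 and 2) joins at step 9.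

Steps most likely to fail:

1. Step 9 (cycloaddition). The 4-alkoxy group donates into the pyrone diene and an aryl alkynyl ether is a weaker nucleophile than a ketene acetal, so the cycloaddition may be slower than oligomerisation of the alkynyl ether or than Claisen rearrangement of the prenyl ethers on prolonged heating. The fallback sets out from 13 and comes back at 18, with the polarity of the ring-forming step inverted. Acetylide 15, generated from 13 as in step 8, would be trapped with ClCO2Me to give methyl 3-(aryloxy)prop-2-ynoate F1, a stable electron-poor alkyne that already carries the ester carbon. Normal-demand Diels–Alder reaction of F1 with 1-methoxy-3-methyl-1-(trimethylsilyloxy)buta-1,3-diene F2 (from methyl 3-methylbut-2-enoate, LiN(iPr)2 and Me3SiCl) in PhMe at 80–110 °C, the diene CH2 terminus bonding to the aryloxy-bearing alkyne carbon, would give cyclohexadiene adduct F3. On mild acidic work-up F3 would lose methanol and the silyl group to give the salicylate methyl 2-(aryloxy)-6-hydroxy-4-methylbenzoate F4. O-Prenylation of F4 (prenyl bromide, K2CO3, DMF) would give 18.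

2. Step 8 (alkynyl ether). The terminal alkynyl ether may be lost by hydration or oligomerisation during work-up and concentration, and the chlorine–lithium exchange may stop short. The fallback sets out from 13 and comes back at 16. Acetylide 15 would be silylated in the flask with Me3SiCl to the C-silylated alkynyl ether F5, which can be chromatographed and stored. Compound 16 would then be released only when needed by protodesilylation (K2CO3, MeOH, 0 °C, which leaves the benzylic silyl ether intact) and taken into step 9 as a toluene solution without concentration.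

3. Step 5 (hydroxymethylation). The salicyl alcohol may condense further with unreacted phenoxide to diarylmethanes, or conversion may stay low. The fallback sets out from 10 and comes back at 11. Magnesium-mediated ortho-formylation (MgCl2, Et3N, paraformaldehyde, MeCN, reflux) would give 2-hydroxy-5-methoxy-3-(prenyloxy)benzaldehyde F6, which cannot condense further, and NaBH4 in MeOH at 0 °C would reduce F6 to 11.

**Further compounds**
F1 | step 9 | methyl 3-[2-{[(tert-butyldimethylsilyl)oxy]methyl}-4-methoxy-6-[(3-methylbut-2-en-1-yl)oxy]phenoxy]prop-2-ynoate | COC(=O)C#COc1c(CO[Si](C)(C)C(C)(C)C)cc(OC)cc1OCC=C(C)C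
F2 | step 9 | 1-methoxy-3-methyl-1-(trimethylsilyloxy)buta-1,3-diene | C=C(C)C=C(OC)O[Si](C)(C)C
F3 | step 9 | methyl 2-[2-{[(tert-butyldimethylsilyl)oxy]methyl}-4-methoxy-6-[(3-methylbut-2-en-1-yl)oxy]phenoxy]-6-methoxy-4-methyl-6-(trimethylsilyloxy)cyclohexa-1,4-diene-1-carboxylate (racemic) | COC(=O)C1=C(Oc2c(CO[Si](C)(C)C(C)(C)C)cc(OC)cc2OCC=C(C)C)CC(C)=CC1(OC)O[Si](C)(C)C
F4 | step 9 | methyl 2-[2-{[(tert-butyldimethylsilyl)oxy]methyl}-4-methoxy-6-[(3-methylbut-2-en-1-yl)oxy]phenoxy]-6-hydroxy-4-methylbenzoate | COC(=O)c1c(O)cc(C)cc1Oc1c(CO[Si](C)(C)C(C)(C)C)cc(OC)cc1OCC=C(C)C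
F5 | step 8 | tert-butyl{[5-methoxy-3-[(3-methylbut-2-en-1-yl)oxy]-2-{[(trimethylsilyl)ethynyl]oxy}phenyl]methoxy}dimethylsilane | C[Si](C)(C)C#COc1c(CO[Si](C)(C)C(C)(C)C)cc(OC)cc1OCC=C(C)C
F6 | step 5 | 2-hydroxy-5-methoxy-3-[(3-methylbut-2-en-1-yl)oxy]benzaldehyde | COc1cc(OCC=C(C)C)c(O)c(C=O)c1
A1 | direct plan | methyl 2-bromo-4-methyl-6-[(3-methylbut-2-en-1-yl)oxy]benzoate | COC(=O)c1c(Br)cc(C)cc1OCC=C(C)C
A2 | direct plan | 2-{[(tert-butyldimethylsilyl)oxy]methyl}-4-methoxy-6-[(3-methylbut-2-en-1-yl)oxy]phenol | COc1cc(CO[Si](C)(C)C(C)(C)C)c(O)c(OCC=C(C)C)c1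
A3 | direct plan | orcinol (5-methylbenzene-1,3-diol) | Cc1cc(O)cc(O)c1
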